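## Structural features

The target is a chalcone whose ring A is a phloroglucinol nucleus. One of its oxygens (O1) is tied into a 2,2-dimethyl-3-hydroxydihydropyran fused across C4a–C8a, so the bicyclic core is a 2,2-dimethylchroman-3-ol with free hydroxyls on C5 and C7. C8, the carbon between O1 and the C7 hydroxyl, carries the (E)-4-hydroxycinnamoyl ketone, and C6 stays unsubstituted. The only stereocenter is C3 (S). It is a secondary carbinol between the quaternary C2 (two methyls and O1) and the benzylic C4 methylene, and with no neighbouring stereocenter its configuration has to come from a reagent. The fragile elements are the E-enone (a Michael acceptor that is reduced under hydrogenolysis), the C7 hydroxyl ortho to the carbonyl (it can add to Cβ and give a flavanone under acid or base), the oxidation-prone ring A with two nucleophilic carbons (C6 and C8), and the tertiary O1–C2 ether. The real difficulties are three: a pyran ring that holds C3 at an oxidation level from which the S carbinol can be set, the choice of C8 over C6 for the acyl group, and the release of three phenols next to an enone. The key step uses the fact that C4–C4a joins an ortho carbon of a symmetric 3,5-dioxygenated aryl ether to the carbon β to the C3 oxygen. That carbon is the terminal carbon of a C3 enol ether, which becomes electrophilic once the enol ether is oxidized, while the quaternary C2 blocks enol ether isomerization and favours ring closure.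

## Logic of the disconnections

**18 to 17.** The three O–benzyl bonds (O5, O7 and the 4-hydroxyphenyl oxygen) are cut last. One ether type then serves from 1 onwards and survives base, titanium alkylidene, anode, aqueous acid, borane and organolithium. The skeleton is not simplified, but protecting-group traffic is reduced to a single unmasking. The forward step must cleave aryl benzyl ethers without hydrogen (the alkene) and without letting benzyl cations alkylate C6.

**17 to 9 and 13.** The C8–C(=O) bond is cut, with C8 as the nucleophile and the acyl carbon as the electrophile. The whole E-enone arrives intact in 13, and the chroman half 9 carries only a halogen. The forward step needs a bromine–lithium exchange that tolerates the C3 hydroxyl (as its lithium alkoxide) and a clean 1,2-addition that stops at the ketone.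

**13 to 10 and 11.** The Cα=Cβ bond is cut, which gives two purchasable compounds. The forward olefination must be E-selective.

**9 to 8.** The C8–Br bond is cut. This removes the only element that distinguishes C8 from C6. The forward bromination must therefore select C8 on steric grounds and stop at one bromine.

**8 to 7.** The C3–H bond is cut, so the stereocenter is erased to a ketone whose two flanks differ strongly in size (quaternary C2 against the C4 methylene). The forward reduction must be enantioface-selective under reagent control.

**7 to 6.** The C3=O group is exchanged for two C3–OMe bonds. This is a functional-group change only. The forward hydrolysis must spare the benzyl ethers and the tertiary ether.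

**6 to 4 and 5.** The C4–C4a bond and one C3–OMe bond are cut. The pyran ring opens to an aryl ether carrying a methyl enol ether, and ring A becomes a symmetric, unsubstituted aryl ether. The forward step must reverse the polarity of the enol ether terminus by oxidation and stop before the more electron-rich product is oxidized further.

**4 to 3.** The C3=CH2 bond is cut, leading back to an ester. The forward methylenation must be non-basic and must leave the enol ether unhydrolysed.

**3 to 1 and 2.** The O1–C2 bond is cut, leading to a symmetric phenol and a tertiary α-bromo ester. The forward O-alkylation must beat elimination of the bromide.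

## Other disconnections considered

**Alternative 1:** The cut runs through C4a–C8a and C7–C8, so ring A and the pyran are taken apart together. This leads to the acyclic diene–ynone A2, in which a 1-methoxy-1,3-bis(trimethylsilyloxy)diene is tethered through C4, C3 and C2 to the oxygen of a cinnamoyl alkynyl ether. In the forward direction an intramolecular Diels–Alder reaction of A2, followed by loss of methanol and silyl hydrolysis on mild acid work-up, would give the bis(tert-butyldimethylsilyl) ether A1 with ring A aromatic.

- In its favour: the substitution pattern of ring A is fixed by connectivity, so the C6/C8 question never arises; here it is better than the chosen plan, which relies on a sterically biased bromination. The C5 and C7 phenols emerge free and only two silyl ethers remain, a gentler end game than BCl3, and again better. The polarity is matched, since the nucleophilic diene terminus C4a meets the β-carbon C8a of the ynone.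
- Against it here: A2 contains a tertiary alkyl alkynyl ether with β-hydrogens on the gem-dimethyl groups, a motif that fragments by a retro-ene path to a ketene and an alkene on warming. The alkyne is deactivated by its oxygen donor and the diene terminus is substituted, so warming would probably be needed. The ynone and the cinnamoyl alkene are Michael acceptors toward the silyl ketene acetal, and the cinnamoyl alkene is a competing dienophile. The C3 stereocenter must still be made separately.
- Comparison: on structure it is more convergent than the chosen plan. On mechanism it forms two bonds in a concerted thermal step, against one bond in a stepwise electrochemical step, and is superior in bonds per step. On step economy the route to A2 is expected to be clearly longer than the whole chosen sequence, and A2 would be far less stable than 4.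

**Alternative 2:** The cut is the C3–O bond, made as part of an oxirane across C3=C4 of the 8-acetylchromene A4. In the forward direction NaOCl with (S,S)-(salen)MnCl (trivalent manganese) would give the (3S,4S)-epoxide A3. Hydride opening at benzylic C4, Claisen–Schmidt condensation and removal of the methoxymethyl groups would follow.

- In its favour: 2,2-dimethylchromenes are among the best substrates for this epoxidation, so enantiocontrol at C3 should be at least as dependable as the reduction of 7, and probably better. The acyl carbon is already on C8, so no bromination or organolithium is needed. The methoxymethyl ethers come off with dilute acid, which is kinder to the enone than BCl3. The chromene is short to make, so the overall count should be lower than in the chosen plan. On all four points this alternative is the equal or the better.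
- Against it here: A3 is a benzylic epoxide on a ring that carries oxygen at C5, C7 and O1, so its C4–O bond should ionize very easily, with rearrangement to a ketone or solvolysis. Hypochlorite can chlorinate C6 and attack the methyl ketone. The C5 substituent peri to C4 may erode selectivity. The hydride must open C4 without reducing the C8 acetyl group. Building A4 from an unsymmetrical acetylphloroglucinol moves the C6/C8 problem to the start.
- Comparison: on structure both plans reach the same chroman, and the chosen plan profits from a symmetric ring A at the moment of ring closure. On mechanism oxygen transfer to an alkene is replaced by hydride delivery to a stable ketone. On step economy the alternative is shorter, but its intermediates are less robust than 6 and 7.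

**Alternative 3:** The cut removes C8–C(=O) and C(=O)–Cα together. In the forward direction the aryl iodide A6, carbon monoxide and 4-(benzyloxy)styrene A7 would be joined with Pd(OAc)2 and a bulky phosphine to give the tribenzyl ether A5, which has the same structure as 17.

- In its favour: two C–C bonds and the E-alkene are formed in one catalytic step. No organolithium is used, so the free C3 hydroxyl needs no deprotonation and the benzyl ethers never see a strong base; this is better functional-group tolerance. A7 is purchasable, so the step that makes 13 disappears and the route is one step shorter.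
- Against it here: A6 has both ortho positions occupied by oxygen substituents. After oxidative addition to zerovalent palladium, CO insertion gives a hindered aroylpalladium, and insertion of an electron-rich styrene into it is slow. Direct Heck arylation (a stilbene) and capture of the acylpalladium by the C3 hydroxyl are therefore likely competitors.
- Comparison: A6 needs the same C8-selective halogenation as 9 and the end game with BCl3 is identical, so the two plans are equal on these points. On mechanism a catalytic acylpalladium path replaces a stoichiometric, cryogenic aryllithium acylation. The latter is the more predictable for a 2,6-dioxygenated aryl group.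

Key step: step 3

Assumption: 1, 2, 10 and 11 are taken as purchasable, and Cp2TiMe2 as its commercial toluene solution.

## Route

Step 1
Reactants: 1 3,5-bis(benzyloxy)phenol; 2 methyl 2-bromo-2-methylpropanoate
Product: 3 methyl 2-[3,5-bis(benzyloxy)phenoxy]-2-methylpropanoate
Conditions: Cs2CO3, DMF, 60 °C (2 in excess)
Reagents that add atoms: none
Why: Williamson-type O-alkylation of a caesium phenoxide with a tertiary α-bromo ester, the standard entry to 2-aryloxy-2-methylpropanoates; the excess of 2 compensates for E2 loss to methyl methacrylate and the benzyl ethers are inert.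

Step 2
Reactants: 3 methyl 2-[3,5-bis(benzyloxy)phenoxy]-2-methylpropanoate
Product: 4 1,3-bis(benzyloxy)-5-(3-methoxy-2-methylbut-3-en-2-yloxy)benzene
Conditions: Cp2TiMe2 (3 equiv), toluene/THF, 65 °C, dark; filtration through basic alumina
Reagents that add atoms: dimethyltitanocene Cp2TiMe2, SMILES C[Ti](C)(C1C=CC=C1)C1C=CC=C1
Why: Petasis methylenation: thermal loss of methane gives Cp2Ti=CH2, which converts the ester carbonyl into the methyl enol ether through an oxatitanacyclobutane; the reagent is non-basic, so the aryloxide is not eliminated, and the quaternary C2 leaves the new alkene no position to migrate to.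

Step 3
Reactants: 4 1,3-bis(benzyloxy)-5-(3-methoxy-2-methylbut-3-en-2-yloxy)benzene; 5 methanol
Product: 6 5,7-bis(benzyloxy)-3,3-dimethoxy-2,2-dimethylchroman
Conditions: RVC anode, Pt cathode, undivided cell, constant current, Et4NOTs (0.1 M), 2,6-lutidine, MeOH/THF 3:7, rt, charge limited to about 2.1 F/mol
Reagents that add atoms: none
Why: This is an anodic olefin coupling of an enol ether with an electron-rich arene, a known class of oxidative cyclization. One electron is removed at the anode from the enol ether (or from the trialkoxyarene, which leads to the same bond), and an ortho carbon of the aryl ether bonds to the terminal methylene carbon, the carbon β to the enol oxygen, creating C4–C4a. The pyran ring closes in the 6-endo-trig mode, the only mode that leaves the unpaired electron on the methoxy-bearing carbon; a 5-exo attack at that carbon would give a primary radical and is not expected. The α-methoxy radical is oxidized a second time to an oxocarbenium ion that methanol traps as the C3 dimethyl ketal, 2,6-lutidine takes the proton from the arenium ion so that ring A is restored, and the cathode reduces the protons to hydrogen. No stereocenter is formed, because C2 and C3 each carry two identical groups. Site selectivity is secured by the substrate: the two ortho carbons are equivalent by symmetry, each para to one benzyloxy group and ortho to the other, and the carbon between the two benzyloxy groups cannot reach the tether. The quaternary C2 excludes enol ether isomerization and its two methyl groups favour the folded conformer. The selectivity that has to be watched is oxidation of 4 in preference to the more electron-rich 6; the handles are constant current, a charge stopped near the theoretical two electrons and lutidine buffering, which also prevents acid-catalysed methanolysis of the enol ether.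

Step 4
Reactants: 6 5,7-bis(benzyloxy)-3,3-dimethoxy-2,2-dimethylchroman
Product: 7 5,7-bis(benzyloxy)-2,2-dimethylchroman-3-one
Conditions: 2 M aq HCl, THF, rt to 40 °C, degassed; crude ketone used at once
Reagents that add atoms: water, SMILES O
Why: Acid hydrolysis of a dimethyl ketal through the oxocarbenium ion; the α-aryloxy group slows ionization, so aqueous mineral acid is chosen over a buffered acid, while the aryl benzyl ethers and the tertiary O1–C2 ether (a cation at C2 would be α to the carbonyl carbon) should survive; air is excluded because the C4 methylene is both benzylic and α to the ketone.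

Step 5
Reactants: 7 5,7-bis(benzyloxy)-2,2-dimethylchroman-3-one
Product: 8 (S)-5,7-bis(benzyloxy)-2,2-dimethylchroman-3-ol
Conditions: (R)-2-methyl-CBS-oxazaborolidine (0.2 equiv), BH3·SMe2 (0.7 equiv), THF, −20 °C, slow addition of 7; MeOH
Reagents that add atoms: none
Why: Corey–Bakshi–Shibata reduction: the ketone oxygen binds the ring boron with the quaternary C2 (large) turned away from the catalyst and the C4 methylene (small) toward it, and the nitrogen-bound borane passes hydride to one face; the (S)-catalyst gives R carbinols from aryl methyl ketones, C2 outranks C4 just as aryl outranks methyl, so the (R)-catalyst should give the S carbinol.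

Step 6
Reactants: 8 (S)-5,7-bis(benzyloxy)-2,2-dimethylchroman-3-ol
Product: 9 (S)-5,7-bis(benzyloxy)-8-bromo-2,2-dimethylchroman-3-ol
Conditions: NBS (1.0 equiv), CH2Cl2, −78 → 0 °C, dark
Reagents that add atoms: N-bromosuccinimide, SMILES O=C1CCC(=O)N1Br
Why: Electrophilic aromatic bromination; C6 and C8 are each flanked by two oxygens, but C6 lies between two freely rotating benzyloxy groups whereas one neighbour of C8 is the ring oxygen held back in the pyran, so C8 is the less hindered site, as is usual for 5,7-bis(benzyloxy)chroman-3-ols; one equivalent at low temperature limits dibromination and the free hydroxyl is tolerated.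

Step 7
Reactants: 10 4-(benzyloxy)benzaldehyde; 11 diethyl {2-[methoxy(methyl)amino]-2-oxoethyl}phosphonate
Product: 13 (E)-3-[4-(benzyloxy)phenyl]-N-methoxy-N-methylprop-2-enamide, via sodium phosphonate carbanion 12 (not isolated)
Conditions: NaH, THF, 0 °C; then 10, 0 °C → rt
Reagents that add atoms: none
Why: Horner–Wadsworth–Emmons olefination of an aromatic aldehyde with an amide-stabilized phosphonate carbanion; reversible addition and syn elimination of diethyl phosphate should give the E-alkene.

Step 8
Reactants: 9 (S)-5,7-bis(benzyloxy)-8-bromo-2,2-dimethylchroman-3-ol; 13 (E)-3-[4-(benzyloxy)phenyl]-N-methoxy-N-methylprop-2-enamide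
Product: 17 (S,E)-1-[5,7-bis(benzyloxy)-3-hydroxy-2,2-dimethylchroman-8-yl]-3-[4-(benzyloxy)phenyl]prop-2-en-1-one, via lithium alkoxide 14 (not isolated), via aryllithium alkoxide 15 (not isolated), via tetrahedral lithium adduct 16 (not isolated)
Conditions: MeLi (1.05 equiv), THF, −78 °C; t-BuLi (2.1 equiv), −78 °C; 13, −78 → −30 °C; aq NH4Cl
Reagents that add atoms: none
Why: Hydroxyl deprotonation, bromine–lithium exchange and acyl substitution of an N-methoxy-N-methylamide: MeLi removes the hydroxyl proton without exchanging the bromide, two equivalents of t-BuLi then give the aryllithium (the second consumes t-BuBr), and 1,2-addition to the amide gives a chelated tetrahedral adduct that releases the ketone only on work-up, so over-addition is avoided and the E-alkene and the C3 alkoxide are untouched.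

Step 9
Reactants: 17 (S,E)-1-[5,7-bis(benzyloxy)-3-hydroxy-2,2-dimethylchroman-8-yl]-3-[4-(benzyloxy)phenyl]prop-2-en-1-one
Product: 18 (S,E)-3-(4-hydroxyphenyl)-1-(3,5,7-trihydroxy-2,2-dimethylchroman-8-yl)prop-2-en-1-one
Conditions: BCl3 (1 M in CH2Cl2, 6 equiv), pentamethylbenzene (10 equiv), CH2Cl2, −78 °C; MeOH, −78 °C → rt
Reagents that add atoms: none
Why: Lewis-acid debenzylation of aryl benzyl ethers with a non-basic cation scavenger: BCl3 binds the ether oxygens (the C7 ether with chelation to the ketone) and the benzyl cations are captured by pentamethylbenzene before they can alkylate C6 or the alkene; at −78 °C the enone, the tertiary O1–C2 ether and the C3 carbinol (held as a borate) should remain intact, and methanol frees the phenols; hydrogenolysis is excluded by the alkene.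

## Compound list

1 | 3,5-bis(benzyloxy)phenol | Oc1cc(OCc2ccccc2)cc(OCc2ccccc2)c1 | starting material
2 | methyl 2-bromo-2-methylpropanoate | COC(=O)C(C)(C)Br | starting material
3 | methyl 2-[3,5-bis(benzyloxy)phenoxy]-2-methylpropanoate | COC(=O)C(C)(C)Oc1cc(OCc2ccccc2)cc(OCc2ccccc2)c1 | intermediate
4 | 1,3-bis(benzyloxy)-5-(3-methoxy-2-methylbut-3-en-2-yloxy)benzene | C=C(OC)C(C)(C)Oc1cc(OCc2ccccc2)cc(OCc2ccccc2)c1 | intermediate
5 | methanol | CO | starting material
6 | 5,7-bis(benzyloxy)-3,3-dimethoxy-2,2-dimethylchroman | CC1(C)Oc2cc(OCc3ccccc3)cc(OCc3ccccc3)c2CC1(OC)OC | intermediate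
7 | 5,7-bis(benzyloxy)-2,2-dimethylchroman-3-one | CC1(C)Oc2cc(OCc3ccccc3)cc(OCc3ccccc3)c2CC1=O | intermediate
8 | (S)-5,7-bis(benzyloxy)-2,2-dimethylchroman-3-ol | CC1(C)Oc2cc(OCc3ccccc3)cc(OCc3ccccc3)c2C[C@@H]1O | intermediate
9 | (S)-5,7-bis(benzyloxy)-8-bromo-2,2-dimethylchroman-3-ol | CC1(C)Oc2c(c(OCc3ccccc3)cc(OCc3ccccc3)c2Br)C[C@@H]1O | intermediate
10 | 4-(benzyloxy)benzaldehyde | O=Cc1ccc(OCc2ccccc2)cc1 | starting material
11 | diethyl {2-[methoxy(methyl)amino]-2-oxoethyl}phosphonate | CCOP(=O)(OCC)CC(=O)N(C)OC | starting material
12 | sodium salt of the carbanion of 11 | CCOP(=O)(OCC)[CH-]C(=O)N(C)OC.[Na+] | intermediate (not isolated)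
13 | (E)-3-[4-(benzyloxy)phenyl]-N-methoxy-N-methylprop-2-enamide | CON(C)C(=O)/C=C/c1ccc(OCc2ccccc2)cc1 | intermediate
14 | lithium (S)-5,7-bis(benzyloxy)-8-bromo-2,2-dimethylchroman-3-olate | CC1(C)Oc2c(c(OCc3ccccc3)cc(OCc3ccccc3)c2Br)C[C@@H]1O[Li] | intermediate (not isolated)
15 | lithium (S)-5,7-bis(benzyloxy)-8-lithio-2,2-dimethylchroman-3-olate | CC1(C)Oc2c(c(OCc3ccccc3)cc(OCc3ccccc3)c2[Li])C[C@@H]1O[Li] | intermediate (not isolated)
16 | dilithium salt of the tetrahedral adduct of 15 and 13 (lithium alkoxide at the former amide carbon, either configuration there, and at C3) | CC1(C)Oc2c(c(OCc3ccccc3)cc(OCc3ccccc3)c2C(O[Li])(/C=C/c2ccc(OCc3ccccc3)cc2)N(C)OC)C[C@@H]1O[Li] | intermediate (not isolated)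
17 | (S,E)-1-[5,7-bis(benzyloxy)-3-hydroxy-2,2-dimethylchroman-8-yl]-3-[4-(benzyloxy)phenyl]prop-2-en-1-one | CC1(C)Oc2c(c(OCc3ccccc3)cc(OCc3ccccc3)c2C(=O)/C=C/c2ccc(OCc3ccccc3)cc2)C[C@@H]1O | intermediate
18 | (S,E)-3-(4-hydroxyphenyl)-1-(3,5,7-trihydroxy-2,2-dimethylchroman-8-yl)prop-2-en-1-one | CC1(C)Oc2c(c(O)cc(O)c2C(=O)/C=C/c2ccc(O)cc2)C[C@@H]1O | target

## Step count and least certain steps

Total step count: 9. Longest linear sequence: 8 steps (steps 1 to 6, 8 and 9, from 1 to 18); step 7 is a one-step side branch.

**Step 3 (key step).** The most likely failures are three. The product may be oxidized further, because ring A of 6 is more electron-rich than that of 4. The tertiary O–C2 bond may cleave in the radical cation. Methanol may add across the enol ether without C–C bond formation. The closure is also an endo attack on a 1,1-disubstituted enol ether, a less usual mode than the exo closures of this reaction class.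
Fallback: it sets out from 3 and returns at 7, so step 4 is not needed. Saponification (LiOH, THF/MeOH/H2O) should give 2-[3,5-bis(benzyloxy)phenoxy]-2-methylpropanoic acid F1. Activation with isobutyl chloroformate and N-methylmorpholine should give the mixed anhydride 2-[3,5-bis(benzyloxy)phenoxy]-2-methylpropanoic isobutyl carbonic anhydride F2, and trimethylsilyldiazomethane should convert it into 3-[3,5-bis(benzyloxy)phenoxy]-1-diazo-3-methylbutan-2-one F3. With dirhodium tetraacetate Rh2(OAc)4 in CH2Cl2 the derived carbenoid should substitute the ortho carbon of the aryl ether. This aromatic C–H insertion is the established way from aryloxy-substituted diazoketones to chroman-3-ones. It forms the same C4–C4a bond and delivers 7.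

**Step 5.** Facial selectivity may be poor. The aryloxy oxygen next to the carbonyl can compete for boron, the small flank is a benzylic methylene and not a methyl group, and uncatalysed borane reduction adds a racemic background.
Fallback: it sets out from 7 and returns at 8. NaBH4 in MeOH should give racemic 5,7-bis(benzyloxy)-2,2-dimethylchroman-3-ol F4. Acylation with (1S,4R)-camphanic chloride (Et3N, DMAP, CH2Cl2) should give the diastereomeric esters (S)-5,7-bis(benzyloxy)-2,2-dimethylchroman-3-yl (1S,4R)-camphanate F5 and (R)-5,7-bis(benzyloxy)-2,2-dimethylchroman-3-yl (1S,4R)-camphanate F6. These are separated by crystallization or chromatography, and F5 is cleaved with LiOH to 8. The same esters can be used to enrich a partly selective batch from step 5.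

**Step 6.** Bromination may occur at C6 or twice, since both positions are activated by two oxygens and the preference for C8 is steric only.
Fallback: it sets out from 1 and returns at 9; the bromine is placed before the ring is made, so that ring closure itself defines C8. Bromination of 1 with NBS and catalytic diisopropylamine in CH2Cl2 (ortho-directed by the hydroxyl) should give 3,5-bis(benzyloxy)-2-bromophenol F7, which is told from the symmetric para isomer by its lack of symmetry. The conditions of steps 1 to 4 should then give in turn:
- methyl 2-[3,5-bis(benzyloxy)-2-bromophenoxy]-2-methylpropanoate F8;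
- 1,5-bis(benzyloxy)-2-bromo-3-(3-methoxy-2-methylbut-3-en-2-yloxy)benzene F9;
- 5,7-bis(benzyloxy)-8-bromo-3,3-dimethoxy-2,2-dimethylchroman F10 (only one ortho carbon is free, so only the 8-bromochroman can form);
- 5,7-bis(benzyloxy)-8-bromo-2,2-dimethylchroman-3-one F11.

Reduction of F11 under the conditions of step 5 gives 9.

**Step 8.** The aryllithium may be quenched by proton transfer (from incompletely deprotonated hydroxyl or from the neighbouring benzylic CH2), the hindered and aggregated dianion may add slowly, or it may add in the conjugate sense to the unsaturated amide.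
Fallback: it sets out from 9 and returns at 17; the enone is assembled by condensation and not delivered intact. After the same lithiation, N-methoxy-N-methylacetamide, a small electrophile that cannot undergo conjugate addition, should give (S)-1-[5,7-bis(benzyloxy)-3-hydroxy-2,2-dimethylchroman-8-yl]ethan-1-one F12. Claisen–Schmidt condensation of F12 with 10 (KOH, EtOH, rt) should give 17.

**Step 9.** The enone may be attacked under the Lewis acid (addition of chloride, closure of the C7 oxygen onto Cβ to a flavanone), C6 may be benzylated, the pyran may open by cleavage of the tertiary O1–C2 bond, or the ethers para to the carbonyl may cleave incompletely.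
Fallback: it sets out from 9 and returns at 18; the benzyl groups are removed before any alkene exists. The ketone (S)-1-[5,7-bis(benzyloxy)-3-hydroxy-2,2-dimethylchroman-8-yl]ethan-1-one F12, made as in the fallback for step 8, is hydrogenolysed (H2, Pd/C, EtOAc) to (S)-1-(3,5,7-trihydroxy-2,2-dimethylchroman-8-yl)ethan-1-one F13. Chloromethyl methyl ether and K2CO3 in acetone should etherify only the C5 hydroxyl, since the C7 hydroxyl is hydrogen-bonded to the ketone, giving (S)-1-[3,7-dihydroxy-5-(methoxymethoxy)-2,2-dimethylchroman-8-yl]ethan-1-one F14. Claisen–Schmidt condensation with purchased 4-(methoxymethoxy)benzaldehyde (KOH, EtOH/H2O) should give (S,E)-1-[3,7-dihydroxy-5-(methoxymethoxy)-2,2-dimethylchroman-8-yl]-3-[4-(methoxymethoxy)phenyl]prop-2-en-1-one F15. HCl in MeOH at rt removes both acetals and gives 18.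

## Further compounds

F1 | step 3 | 2-[3,5-bis(benzyloxy)phenoxy]-2-methylpropanoic acid | CC(C)(Oc1cc(OCc2ccccc2)cc(OCc2ccccc2)c1)C(=O)O
F2 | step 3 | 2-[3,5-bis(benzyloxy)phenoxy]-2-methylpropanoic isobutyl carbonic anhydride | CC(C)COC(=O)OC(=O)C(C)(C)Oc1cc(OCc2ccccc2)cc(OCc2ccccc2)c1
F3 | step 3 | 3-[3,5-bis(benzyloxy)phenoxy]-1-diazo-3-methylbutan-2-one | CC(C)(Oc1cc(OCc2ccccc2)cc(OCc2ccccc2)c1)C(=O)C=[N+]=[N-]
F4 | step 5 | racemic 5,7-bis(benzyloxy)-2,2-dimethylchroman-3-ol | CC1(C)Oc2cc(OCc3ccccc3)cc(OCc3ccccc3)c2CC1O
F5 | step 5 | (S)-5,7-bis(benzyloxy)-2,2-dimethylchroman-3-yl (1S,4R)-camphanate | CC1(C)[C@@]2(C)CC[C@@]1(OC2=O)C(=O)O[C@H]1Cc2c(OCc3ccccc3)cc(OCc3ccccc3)cc2OC1(C)C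
F6 | step 5 | (R)-5,7-bis(benzyloxy)-2,2-dimethylchroman-3-yl (1S,4R)-camphanate | CC1(C)[C@@]2(C)CC[C@@]1(OC2=O)C(=O)O[C@@H]1Cc2c(OCc3ccccc3)cc(OCc3ccccc3)cc2OC1(C)C
F7 | step 6 | 3,5-bis(benzyloxy)-2-bromophenol | Oc1cc(OCc2ccccc2)cc(OCc2ccccc2)c1Br
F8 | step 6 | methyl 2-[3,5-bis(benzyloxy)-2-bromophenoxy]-2-methylpropanoate | COC(=O)C(C)(C)Oc1cc(OCc2ccccc2)cc(OCc2ccccc2)c1Br
F9 | step 6 | 1,5-bis(benzyloxy)-2-bromo-3-(3-methoxy-2-methylbut-3-en-2-yloxy)benzene | C=C(OC)C(C)(C)Oc1cc(OCc2ccccc2)cc(OCc2ccccc2)c1Br
F10 | step 6 | 5,7-bis(benzyloxy)-8-bromo-3,3-dimethoxy-2,2-dimethylchroman | CC1(C)Oc2c(c(OCc3ccccc3)cc(OCc3ccccc3)c2Br)CC1(OC)OC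
F11 | step 6 | 5,7-bis(benzyloxy)-8-bromo-2,2-dimethylchroman-3-one | CC1(C)Oc2c(c(OCc3ccccc3)cc(OCc3ccccc3)c2Br)CC1=O
F12 | step 8 | (S)-1-[5,7-bis(benzyloxy)-3-hydroxy-2,2-dimethylchroman-8-yl]ethan-1-one | CC1(C)Oc2c(c(OCc3ccccc3)cc(OCc3ccccc3)c2C(C)=O)C[C@@H]1O
F13 | step 9 | (S)-1-(3,5,7-trihydroxy-2,2-dimethylchroman-8-yl)ethan-1-one | CC1(C)Oc2c(c(O)cc(O)c2C(C)=O)C[C@@H]1O
F14 | step 9 | (S)-1-[3,7-dihydroxy-5-(methoxymethoxy)-2,2-dimethylchroman-8-yl]ethan-1-one | CC1(C)Oc2c(c(OCOC)cc(O)c2C(C)=O)C[C@@H]1O
F15 | step 9 | (S,E)-1-[3,7-dihydroxy-5-(methoxymethoxy)-2,2-dimethylchroman-8-yl]-3-[4-(methoxymethoxy)phenyl]prop-2-en-1-one | CC1(C)Oc2c(c(OCOC)cc(O)c2C(=O)/C=C/c2ccc(OCOC)cc2)C[C@@H]1O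
A1 | alternative 1 | (S,E)-3-[4-(tert-butyldimethylsilyloxy)phenyl]-1-[3-(tert-butyldimethylsilyloxy)-5,7-dihydroxy-2,2-dimethylchroman-8-yl]prop-2-en-1-one | CC1(C)Oc2c(c(O)cc(O)c2C(=O)/C=C/c2ccc(O[Si](C)(C)C(C)(C)C)cc2)C[C@@H]1O[Si](C)(C)C(C)(C)C
A2 | alternative 1 | (E)-5-[4-(tert-butyldimethylsilyloxy)phenyl]-1-{[(3S)-3-(tert-butyldimethylsilyloxy)-8-methoxy-2-methyl-6,8-bis(trimethylsilyloxy)octa-5,7-dien-2-yl]oxy}pent-4-en-1-yn-3-one | COC(O[Si](C)(C)C)=CC(O[Si](C)(C)C)=CC[C@H](O[Si](C)(C)C(C)(C)C)C(C)(C)OC#CC(=O)/C=C/c1ccc(O[Si](C)(C)C(C)(C)C)cc1
A3 | alternative 2 | (3S,4S)-8-acetyl-3,4-epoxy-5,7-bis(methoxymethoxy)-2,2-dimethylchroman | CC1(C)Oc2c(c(OCOC)cc(OCOC)c2C(C)=O)[C@@H]3O[C@H]13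
A4 | alternative 2 | 1-[5,7-bis(methoxymethoxy)-2,2-dimethyl-2H-chromen-8-yl]ethan-1-one | CC1(C)Oc2c(c(OCOC)cc(OCOC)c2C(C)=O)C=C1
A5 | alternative 3 | (S,E)-1-[5,7-bis(benzyloxy)-3-hydroxy-2,2-dimethylchroman-8-yl]-3-[4-(benzyloxy)phenyl]prop-2-en-1-one | CC1(C)Oc2c(c(OCc3ccccc3)cc(OCc3ccccc3)c2C(=O)/C=C/c2ccc(OCc3ccccc3)cc2)C[C@@H]1O
A6 | alternative 3 | (S)-5,7-bis(benzyloxy)-8-iodo-2,2-dimethylchroman-3-ol | CC1(C)Oc2c(c(OCc3ccccc3)cc(OCc3ccccc3)c2I)C[C@@H]1O
A7 | alternative 3 | 4-(benzyloxy)styrene | C=Cc1ccc(OCc2ccccc2)cc1
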